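## The problem

Compound 29 is a bicyclic diterpenoid of the labdane type in the enantiomeric series (labdane numbering is used throughout: ring carbons C1–C10, chain C11–C15, methyls C16 on C13, C17 on C8, C18/C19 on C4, C20 on C10). Rings A and B form a trans-decalin that shares the C5–C10 bond. C10 is quaternary and carries a methyl group, C4 a gem-dimethyl group, ring A a 2-oxo-3-hydroxy unit and ring B a trisubstituted C7=C8 alkene. C9 carries a five-carbon chain that ends in an (E)-allylic acetate. There are four stereocentres: C3 (S), C5 (S), C9 (R) and C10 (S). C5, C9 and C10 are contiguous, and their relation (trans fusion, C9 chain cis to the C10 methyl) is what a suprafacial cycloaddition delivers. C3 stands apart, equatorial and cis to the C10 methyl; it is the one centre that can be bought, so it should control the other three. C2 ends as a carbonyl, so until then it can serve as a second, expendable centre that reinforces C3. Three groups must appear late: the α-ketol enolises under base (epimerisation at C3, ketol shift), the allylic acetate does not survive hydrides, carbanions, strong Lewis acids or zerovalent palladium, and the C7=C8 alkene moves to C8=C9 under acid. The enabling feature is that cutting C5–C10 and C8–C9 opens both rings at once. What remains is a C9=C10 (E)-enoate (C11 ester, C10 methyl) and a C5=C6–C7=C8 diene, joined by the chain C1–C4 that bears the C2 and C3 oxygens and the gem-dimethyl group. The price is that the ring B alkene is formed at C6–C7 and must be moved, and that C11 must be extended by five carbons.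

## Retrosynthesis

**Unmasking the α-ketol (29 ⇐ 28 ⇐ 27 ⇐ 26).** No skeletal bond is cut. The C3 hydroxyl is carried as a 2-naphthylmethyl ether and the C2 carbonyl as a silyl-protected carbinol. A C2 ketone would not survive the hydride and Grignard steps, and a free C3 hydroxyl would be oxidised with C2. The order is therefore desilylation of 26 to 27, oxidation to 28, then neutral oxidative removal of the naphthylmethyl group. The forward steps must be non-basic so that C3 and the acetate are kept.

**Side chain (26 ⇐ 23 + 24).** The C11–C12 bond is cut. The nucleophile is the Grignard reagent from iodide 23 and the electrophile is the C5 chloroacetate 24, which brings C12–C16, the (E)-alkene and the acetate in one step. Building the chain through a methyl ketone and an olefination would take four to five steps and would leave an E/Z problem. The coupling must substitute at the CH2Cl carbon and must spare the acetate. Iodide 23 comes from ester 21 through alcohol 22.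

**Alkene position (21 ⇐ 20 ⇐ 18 ⇐ 17 ⇐ 15).** A cycloaddition that forms C5–C10 and C8–C9 necessarily leaves the alkene at C6–C7. It is moved through C7 oxygenation: hydroboration to 17, oxidation to ketone 18, the more substituted enol triflate 20, and reduction to 21. A one-step metal-hydride isomerisation of 15 would be shorter, but it could run on to the C8=C9 alkene conjugated with the ester, so it is kept as a fallback. The forward steps need boron on C7 and enolisation toward C8.

**Key disconnection (15 ⇐ 14).** C5–C10 and C8–C9 are cut together. Trienoate 14 is acyclic and has only two stereocentres. The forward intramolecular Diels–Alder reaction must close rings A and B and set C5, C8, C9 and C10 under the control of C2 and C3. Stepwise annulations would set these centres one at a time and would need an outside source of asymmetry for the quaternary C10.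

**Enoate and C2 (14 ⇐ 13 ⇐ 9 + 12).** The C1–C2 bond is cut. A vinylogous aldol reaction of the silyl dienolate 12 (from ester 10) with aldehyde 9 delivers C1, C9, C10, C11, the C10 methyl, the (E)-enoate and the C2 carbinol in one step. The reverse polarity, a C1 organometal added to a but-2-ynoate, was set aside because a metal on C1 is β to the C2 oxygen and would eliminate. An aldol that makes C2–C3 from a glycolate would leave C1 at the carboxyl level. The forward reaction must give the 2,3-syn isomer. This is why C3 carries a chelating benzyl-type ether and not a silyl ether, and the 2-naphthylmethyl group is chosen because it also tolerates the Lewis acid of the key step better than a 4-methoxybenzyl ether.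

**Diene and chiral pool (9 ⇐ 8 ⇐ 4 + 6; 4 ⇐ 3 ⇐ 2 ⇐ 1; 6 ⇐ 5).** The C5=C6 bond is cut by an (E)-selective Wittig reaction between aldehyde 4 and the ylide from phosphonium salt 6, which is made from bromide 5. Aldehyde 4 maps onto (S)-pantolactone 1: the carbinol is C3, the quaternary carbon is C4, the lactone carbonyl is C2 and the CH2O group is C5. Protection to 2, Weinreb opening to 3 and oxidation give 4. The amide holds C2 at the acyl level until it is reduced to aldehyde 9. The chiral pool thus supplies C3 and the gem-dimethyl group with no asymmetric step.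

## Roads not taken

Alternative 1: The cut is C9–C10 plus C5–C6. The tetrasubstituted enol silane of a ring A ketone would add, under a strong Lewis acid, to the β-carbon of an (E)-enone that carries the ketal-masked chain, and base would then close ring B by aldol condensation to give enone A1. Its merit is convergence: C11–C13 and C16 arrive with ring B, so no late sp3–sp3 coupling is needed. In this respect it is better than the chosen plan, which must make the C11–C12 bond with a hindered Grignard reagent. Its weak points lie in what A1 lacks. The quaternary C10 is formed intermolecularly next to the new C9 centre, with only a remote C2 silyl ether to set their relative and absolute configuration. A1 has no C3 oxygen, no C17 methyl and an sp2 C5. It would still need C8 methylation, an enone reduction that fixes C5, removal of the C7 oxygen with formation of C7=C8, hydroxylation at C3 in competition with C1, and a two-carbon extension of the ketal. The chosen plan sets its centres in one step from a tether of known configuration and carries the C3 oxygen and C17 from the start.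

Alternative 2: The cut is C1–C10 plus C4–C5. A chiral oxazaborolidinium Lewis acid would catalyse the Diels–Alder reaction of a methyl-bearing double bond of quinone A3 with silyloxydiene A4 to give the cis-fused adduct A2. This road has clear merits. Enantiocontrol is catalytic and not drawn from the chiral pool. A2 already holds the C7=C8 alkene with its methyl, for which the chosen plan spends four steps. The C2=C3 enol silane could give the 2-oxo-3-hydroxy unit by a single Rubottom oxidation, where the chosen plan needs three unmasking steps. Against this, A4 has a fully substituted terminus with one methyl necessarily inside, and it must add to a trisubstituted quinone double bond, so the cycloaddition is expected to be sluggish. C5 must be epimerised to the trans fusion and the C6 carbonyl must be removed. Most seriously, C9 is a ketone flanked by the quaternary C10: attaching C11 there, removing the oxygen and setting C9 is a long and uncertain sequence. The chosen plan sets against it a cycloaddition that installs C9 with its carbon substituent and its configuration directly.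

Alternative 3: The cut is C9–C10 alone. A cis-triene (C10=C5–C6=C7–C8=C9), released by semihydrogenation of a dienyne, would close thermally by disrotatory 6π electrocyclisation to diene A5. It is the shortest way to the bicycle, ring A comes from a known hydroxylated trimethylcyclohexene building block, and the C11 ester and C8 methyl are in place; in step count to the decalin it beats the chosen plan. Its weak points are these. The closure creates the quaternary C10 at a fully substituted triene terminus, so it is slow, reversible and in competition with 1,7-hydrogen shifts. The sense of rotation, and with it C9 and C10, is governed only by the remote C2 silyl ether. A5 is a 5,7-diene whose C5=C6 bond must be saturated with trans fusion while C7=C8 is kept. There is no C3 oxygen. The chosen plan is longer but controls every centre from C3 and never has to differentiate two ring alkenes.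

Key step: step 10

Remark: (S)-pantolactone 1 and the (E)-chloroacetate 24 are taken as purchasable; silyl dienolate 12 is used as the mixture of C1=C2 isomers that step 7 gives, since this geometry is lost in step 8.

## Route

Step 1
Reactants: 1 (S)-pantolactone
Product: 2 (3S)-4,4-dimethyl-3-(naphthalen-2-ylmethoxy)oxolan-2-one
Conditions: 2-(bromomethyl)naphthalene, Ag2O, CH2Cl2, 25 °C, dark
Reagents that add atoms: 2-(bromomethyl)naphthalene, BrCc1ccc2ccccc2c1
Why: Williamson-type O-alkylation promoted by Ag2O under neutral conditions, so the lactone is not enolised and C3 keeps its configuration; the naphthylmethyl ether can chelate in step 8, withstands alkylaluminium chlorides better than a 4-methoxybenzyl ether and is still cleaved by DDQ.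

Step 2
Reactants: 2 (3S)-4,4-dimethyl-3-(naphthalen-2-ylmethoxy)oxolan-2-one
Product: 3 (2S)-4-hydroxy-N-methoxy-N,3,3-trimethyl-2-(naphthalen-2-ylmethoxy)butanamide
Conditions: MeNH(OMe)·HCl, AlMe3, CH2Cl2, 0 → 25 °C; aqueous potassium sodium tartrate
Reagents that add atoms: N,O-dimethylhydroxylamine hydrochloride, CNOC.Cl
Why: Weinreb aminolysis of the lactone by the aluminium amide; it frees the C5 hydroxyl and keeps C2 at the acyl level. Crude 3 is oxidised at once because the gem-dimethyl group favours relactonisation.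

Step 3
Reactants: 3 (2S)-4-hydroxy-N-methoxy-N,3,3-trimethyl-2-(naphthalen-2-ylmethoxy)butanamide
Product: 4 (2S)-N-methoxy-N,3,3-trimethyl-2-(naphthalen-2-ylmethoxy)-4-oxobutanamide
Conditions: Dess–Martin periodinane, NaHCO3, CH2Cl2, 0 → 25 °C
Reagents that add atoms: none
Why: Dess–Martin oxidation of the neopentyl primary alcohol under buffered conditions; the aldehyde has no α-hydrogen, and the Weinreb amide and C3 are untouched.

Step 4
Reactants: 5 (E)-1-bromobut-2-ene
Product: 6 tributyl[(2E)-but-2-en-1-yl]phosphonium bromide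
Conditions: PBu3, MeCN, 25 °C
Reagents that add atoms: tributylphosphine, CCCCP(CCCC)CCCC
Why: SN2 quaternisation of the primary allylic bromide by the phosphine (phosphonium salt formation); the (E)-alkene is not involved.

Step 5
Reactants: 4 (2S)-N-methoxy-N,3,3-trimethyl-2-(naphthalen-2-ylmethoxy)-4-oxobutanamide; 6 tributyl[(2E)-but-2-en-1-yl]phosphonium bromide
Product: 8 (2S,4E,6E)-N-methoxy-N,3,3-trimethyl-2-(naphthalen-2-ylmethoxy)octa-4,6-dienamide, via phosphorus ylide 7 (not isolated)
Conditions: KOt-Bu (slight deficit), THF, −78 → 25 °C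
Reagents that add atoms: none
Why: Wittig olefination with an allylic trialkylphosphonium ylide, a reagent class that reacts at its α-carbon and gives (E)-alkenes through reversible oxaphosphetane formation; the quaternary C4 next to the aldehyde adds to the E preference and the butenyl (E)-bond is carried over. The deficit of base keeps the α-alkoxy amide centre from epimerising.

Step 6
Reactants: 8 (2S,4E,6E)-N-methoxy-N,3,3-trimethyl-2-(naphthalen-2-ylmethoxy)octa-4,6-dienamide
Product: 9 (2S,4E,6E)-3,3-dimethyl-2-(naphthalen-2-ylmethoxy)octa-4,6-dienal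
Conditions: i-Bu2AlH, THF, −78 °C; aqueous potassium sodium tartrate
Reagents that add atoms: none
Why: Weinreb amide reduction; the chelated tetrahedral aluminium intermediate collapses only on work-up, so the aldehyde is not reduced further. Crude 9 is used directly to avoid epimerisation of the α-alkoxy aldehyde.

Step 7
Reactants: 10 methyl 3-methylbut-2-enoate
Product: 12 1-methoxy-3-methyl-1-(trimethylsilyloxy)buta-1,3-diene, via lithium dienolate 11 (not isolated)
Conditions: LiN(i-Pr)2 (from i-Pr2NH, n-BuLi), THF, −78 °C; Me3SiCl, −78 → 25 °C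
Reagents that add atoms: chlorotrimethylsilane, C[Si](C)(C)Cl
Why: γ-deprotonation of the β,β-dimethylacrylate and O-silylation of the dienolate (silyl ketene acetal formation) give the vinylogous nucleophile.

Step 8
Reactants: 9 (2S,4E,6E)-3,3-dimethyl-2-(naphthalen-2-ylmethoxy)octa-4,6-dienal; 12 1-methoxy-3-methyl-1-(trimethylsilyloxy)buta-1,3-diene
Product: 13 methyl (2E,5S,6S,8E,10E)-5-hydroxy-3,7,7-trimethyl-6-(naphthalen-2-ylmethoxy)dodeca-2,8,10-trienoate
Conditions: MgBr2·OEt2, CH2Cl2, −78 → −20 °C; 1 M HCl
Reagents that add atoms: none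
Why: Vinylogous Mukaiyama aldol reaction: the silyl dienolate attacks through its γ-carbon (C1) and the s-trans arrangement gives the (E)-enoate, any (Z)-isomer being removed as its δ-lactone. Magnesium chelation between the aldehyde oxygen and the C3 ether directs attack to the face opposite the quaternary C4, which sets C2 as S (2,3-syn).

Step 9
Reactants: 13 methyl (2E,5S,6S,8E,10E)-5-hydroxy-3,7,7-trimethyl-6-(naphthalen-2-ylmethoxy)dodeca-2,8,10-trienoate
Product: 14 methyl (2E,5S,6S,8E,10E)-5-(tert-butyldimethylsilyloxy)-3,7,7-trimethyl-6-(naphthalen-2-ylmethoxy)dodeca-2,8,10-trienoate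
Conditions: TBSOTf, 2,6-lutidine, CH2Cl2, −78 → 0 °C
Reagents that add atoms: tert-butyldimethylsilyl trifluoromethanesulfonate, CC(C)(C)[Si](C)(C)OS(=O)(=O)C(F)(F)F
Why: Silylation of the secondary alcohol with a silyl triflate and a hindered base; the TBS ether survives the Lewis acid of step 10 and all later steps and is the group removed first at the end.

Step 10
Reactants: 14 methyl (2E,5S,6S,8E,10E)-5-(tert-butyldimethylsilyloxy)-3,7,7-trimethyl-6-(naphthalen-2-ylmethoxy)dodeca-2,8,10-trienoate
Product: 15 methyl (1R,2R,4aS,6S,7S,8aR)-7-(tert-butyldimethylsilyloxy)-2,5,5,8a-tetramethyl-6-(naphthalen-2-ylmethoxy)-1,2,4a,5,6,7,8,8a-octahydronaphthalene-1-carboxylate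
Conditions: MeAlCl2 (2.2 equiv), CH2Cl2, −78 → 0 °C
Reagents that add atoms: none
Why: Lewis acid-promoted intramolecular Diels–Alder reaction of a 1,7,9-decatrienoate with a four-atom tether, the closest known class being alkylaluminium chloride-promoted cyclisations of such trienoates, β-methyl enoates included, to trans-fused decalins. MeAlCl2 binds the ester carbonyl, lowers the LUMO of the trisubstituted dienophile, and the concerted, asynchronous, suprafacial [4+2] addition forms C8–C9 and C5–C10. Ring B is the new cyclohexene closed by both bonds; ring A is closed by the C5–C10 bond alone, with the chain C1–C4 folded as a chair (six-membered carbocycle, fused mode). C9 and C10 take their relation from the (E)-enoate, so the ester and the C10 methyl are cis. C5 is set by the ester-endo transition state, in which the tether lies anti to the ester and the ring fusion becomes trans. C8 follows from the (E)-diene terminus and the endo mode, its methyl cis to the ester (this centre is erased later). Of the two chair-like endo transition states only one keeps the C2 silyl ether and the C3 naphthylmethyl ether equatorial, while the other would place the C2 group syn-axial to the C4 and C10 methyls, so C3 from pantolactone and C2 from the aldol fix the absolute sense at C5, C9 and C10. The step needs endo and facial selectivity; the Lewis acid-bound ester secures the first, and the two equatorial ethers together with the gem-dimethyl group, which favours the folded conformer, secure the second.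

Step 11
Reactants: 15 methyl (1R,2R,4aS,6S,7S,8aR)-7-(tert-butyldimethylsilyloxy)-2,5,5,8a-tetramethyl-6-(naphthalen-2-ylmethoxy)-1,2,4a,5,6,7,8,8a-octahydronaphthalene-1-carboxylate
Product: 17 methyl (1R,2S,3S,4aS,6S,7S,8aR)-7-(tert-butyldimethylsilyloxy)-3-hydroxy-2,5,5,8a-tetramethyl-6-(naphthalen-2-ylmethoxy)decahydronaphthalene-1-carboxylate, via C7 alkylborane 16 (not isolated)
Conditions: BH3·SMe2, THF, 0 → 25 °C; NaOH, H2O2, 0 °C
Reagents that add atoms: hydrogen peroxide, OO
Why: Hydroboration–oxidation; borane adds syn from the face opposite the C10 and C8 methyls and places boron on C7, because C6 is screened on one face by the axial C4 and C10 methyls and on the other by the equatorial C4 methyl. The hindered ester reacts more slowly than the alkene, and the C7 configuration is of no account since it is oxidised next.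

Step 12
Reactants: 17 methyl (1R,2S,3S,4aS,6S,7S,8aR)-7-(tert-butyldimethylsilyloxy)-3-hydroxy-2,5,5,8a-tetramethyl-6-(naphthalen-2-ylmethoxy)decahydronaphthalene-1-carboxylate
Product: 18 methyl (1R,2S,4aS,6S,7S,8aR)-7-(tert-butyldimethylsilyloxy)-2,5,5,8a-tetramethyl-6-(naphthalen-2-ylmethoxy)-3-oxodecahydronaphthalene-1-carboxylate
Conditions: Dess–Martin periodinane, NaHCO3, CH2Cl2, 25 °C
Reagents that add atoms: none
Why: Dess–Martin oxidation of the secondary alcohol; the neutral conditions leave both ethers and the ester alone, and any epimerisation at C8 next to the ketone is without consequence.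

Step 13
Reactants: 18 methyl (1R,2S,4aS,6S,7S,8aR)-7-(tert-butyldimethylsilyloxy)-2,5,5,8a-tetramethyl-6-(naphthalen-2-ylmethoxy)-3-oxodecahydronaphthalene-1-carboxylate
Product: 20 methyl (1S,4aS,6S,7S,8aR)-7-(tert-butyldimethylsilyloxy)-2,5,5,8a-tetramethyl-6-(naphthalen-2-ylmethoxy)-3-(trifluoromethylsulfonyloxy)-1,4,4a,5,6,7,8,8a-octahydronaphthalene-1-carboxylate, via bromomagnesium enolate 19 (not isolated)
Conditions: i-Pr2NMgBr (from i-Pr2NH, EtMgBr), Et2O/THF, 25 °C; PhNTf2, 25 °C
Reagents that add atoms: N-phenylbis(trifluoromethanesulfonimide), O=S(=O)(N(c1ccccc1)S(=O)(=O)C(F)(F)F)C(F)(F)F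
Why: Regioselective enol triflate formation through the thermodynamic enolate: the magnesium amide enolises reversibly, so the more substituted C7–C8 enolate accumulates (C8 equilibrates on the way), and O-sulfonylation fixes it. The hindered amide does not attack the ester.

Step 14
Reactants: 20 methyl (1S,4aS,6S,7S,8aR)-7-(tert-butyldimethylsilyloxy)-2,5,5,8a-tetramethyl-6-(naphthalen-2-ylmethoxy)-3-(trifluoromethylsulfonyloxy)-1,4,4a,5,6,7,8,8a-octahydronaphthalene-1-carboxylate
Product: 21 methyl (1R,4aS,6S,7S,8aR)-7-(tert-butyldimethylsilyloxy)-2,5,5,8a-tetramethyl-6-(naphthalen-2-ylmethoxy)-1,4,4a,5,6,7,8,8a-octahydronaphthalene-1-carboxylate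
Conditions: Pd(OAc)2 (5 mol %), PPh3, HCO2H, Bu3N, DMF, 60 °C
Reagents that add atoms: none
Why: Palladium-catalysed formate reduction of an enol triflate (oxidative addition, exchange to the formate, loss of CO2, C–H reductive elimination); the alkene stays where the triflate was, giving C7=C8. The weak amine base is not expected to move the β,γ-alkene into conjugation with the ester.

Step 15
Reactants: 21 methyl (1R,4aS,6S,7S,8aR)-7-(tert-butyldimethylsilyloxy)-2,5,5,8a-tetramethyl-6-(naphthalen-2-ylmethoxy)-1,4,4a,5,6,7,8,8a-octahydronaphthalene-1-carboxylate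
Product: 22 [(1R,4aS,6S,7S,8aR)-7-(tert-butyldimethylsilyloxy)-2,5,5,8a-tetramethyl-6-(naphthalen-2-ylmethoxy)-1,4,4a,5,6,7,8,8a-octahydronaphthalen-1-yl]methanol
Conditions: i-Bu2AlH, CH2Cl2, −78 → 0 °C; aqueous potassium sodium tartrate
Reagents that add atoms: none
Why: Ester reduction by the aluminium hydride to the primary alcohol; no base is present that could epimerise C9 or conjugate the alkene.

Step 16
Reactants: 22 [(1R,4aS,6S,7S,8aR)-7-(tert-butyldimethylsilyloxy)-2,5,5,8a-tetramethyl-6-(naphthalen-2-ylmethoxy)-1,4,4a,5,6,7,8,8a-octahydronaphthalen-1-yl]methanol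
Product: 23 (1R,4aS,6S,7S,8aR)-7-(tert-butyldimethylsilyloxy)-1-(iodomethyl)-2,5,5,8a-tetramethyl-6-(naphthalen-2-ylmethoxy)-1,4,4a,5,6,7,8,8a-octahydronaphthalene
Conditions: I2, PPh3, imidazole, CH2Cl2, 0 → 25 °C
Reagents that add atoms: iodine, II
Why: Appel-type iodination; iodide displaces the oxyphosphonium group by SN2 at the primary C11, without cationic intermediates that could involve the homoallylic alkene.

Step 17
Reactants: 23 (1R,4aS,6S,7S,8aR)-7-(tert-butyldimethylsilyloxy)-1-(iodomethyl)-2,5,5,8a-tetramethyl-6-(naphthalen-2-ylmethoxy)-1,4,4a,5,6,7,8,8a-octahydronaphthalene; 24 (E)-4-chloro-3-methylbut-2-enyl acetate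
Product: 26 (2E)-5-[(1R,4aS,6S,7S,8aS)-7-(tert-butyldimethylsilyloxy)-2,5,5,8a-tetramethyl-6-(naphthalen-2-ylmethoxy)-1,4,4a,5,6,7,8,8a-octahydronaphthalen-1-yl]-3-methylpent-2-en-1-yl acetate, via Grignard reagent 25 (not isolated)
Conditions: Mg, THF, 35 °C; then added slowly to 24, Li2CuCl4 (3 mol %), THF, −78 → −20 °C
Reagents that add atoms: none
Why: Copper-catalysed cross-coupling of a Grignard reagent with a primary allylic chloride; substitution occurs at the CH2Cl carbon with retention of the (E)-alkene and forms C11–C12. At low temperature and with inverse addition the chloride reacts much faster than the allylic acetate or its carbonyl.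

Step 18
Reactants: 26 (2E)-5-[(1R,4aS,6S,7S,8aS)-7-(tert-butyldimethylsilyloxy)-2,5,5,8a-tetramethyl-6-(naphthalen-2-ylmethoxy)-1,4,4a,5,6,7,8,8a-octahydronaphthalen-1-yl]-3-methylpent-2-en-1-yl acetate
Product: 27 (2E)-5-[(1R,4aS,6S,7S,8aS)-7-hydroxy-2,5,5,8a-tetramethyl-6-(naphthalen-2-ylmethoxy)-1,4,4a,5,6,7,8,8a-octahydronaphthalen-1-yl]-3-methylpent-2-en-1-yl acetate
Conditions: HF·pyridine, pyridine, THF, 0 → 25 °C
Reagents that add atoms: none
Why: Fluoride-induced desilylation; buffered HF·pyridine removes the C2 silyl ether without touching the allylic acetate, the alkenes or the naphthylmethyl ether.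

Step 19
Reactants: 27 (2E)-5-[(1R,4aS,6S,7S,8aS)-7-hydroxy-2,5,5,8a-tetramethyl-6-(naphthalen-2-ylmethoxy)-1,4,4a,5,6,7,8,8a-octahydronaphthalen-1-yl]-3-methylpent-2-en-1-yl acetate
Product: 28 (2E)-3-methyl-5-[(1R,4aS,6S,8aS)-2,5,5,8a-tetramethyl-6-(naphthalen-2-ylmethoxy)-7-oxo-1,4,4a,5,6,7,8,8a-octahydronaphthalen-1-yl]pent-2-en-1-yl acetate
Conditions: Dess–Martin periodinane, NaHCO3, CH2Cl2, 25 °C
Reagents that add atoms: none
Why: Dess–Martin oxidation of the C2 alcohol to the ketone; the conditions are non-basic, so the α-alkoxy ketone does not epimerise at C3.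

Step 20
Reactants: 28 (2E)-3-methyl-5-[(1R,4aS,6S,8aS)-2,5,5,8a-tetramethyl-6-(naphthalen-2-ylmethoxy)-7-oxo-1,4,4a,5,6,7,8,8a-octahydronaphthalen-1-yl]pent-2-en-1-yl acetate
Product: 29 (2E)-5-[(1R,4aS,6S,8aS)-6-hydroxy-2,5,5,8a-tetramethyl-7-oxo-1,4,4a,5,6,7,8,8a-octahydronaphthalen-1-yl]-3-methylpent-2-en-1-yl acetate
Conditions: DDQ, CH2Cl2/pH 7 buffer, 0 → 25 °C
Reagents that add atoms: none
Why: Oxidative cleavage of the 2-naphthylmethyl ether by DDQ (hydride abstraction, then hydrolysis of the oxocarbenium ion) under neutral buffered conditions; the α-ketol, the allylic acetate and both trisubstituted alkenes are not affected and C3 keeps its configuration.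

## Compound list

1 | (S)-pantolactone, (3S)-3-hydroxy-4,4-dimethyloxolan-2-one | O=C1OCC(C)(C)[C@@H]1O | starting material
2 | (3S)-4,4-dimethyl-3-(naphthalen-2-ylmethoxy)oxolan-2-one | O=C1OCC(C)(C)[C@@H]1OCc1ccc2ccccc2c1 | intermediate
3 | (2S)-4-hydroxy-N-methoxy-N,3,3-trimethyl-2-(naphthalen-2-ylmethoxy)butanamide | CON(C)C(=O)[C@@H](OCc1ccc2ccccc2c1)C(C)(C)CO | intermediate
4 | (2S)-N-methoxy-N,3,3-trimethyl-2-(naphthalen-2-ylmethoxy)-4-oxobutanamide | CON(C)C(=O)[C@@H](OCc1ccc2ccccc2c1)C(C)(C)C=O | intermediate
5 | (E)-1-bromobut-2-ene | C/C=C/CBr | starting material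
6 | tributyl[(2E)-but-2-en-1-yl]phosphonium bromide | C/C=C/C[P+](CCCC)(CCCC)CCCC.[Br-] | intermediate
7 | tributyl[(2E)-but-2-en-1-ylidene]phosphorane (ylide) | C/C=C/C=P(CCCC)(CCCC)CCCC | intermediate
8 | (2S,4E,6E)-N-methoxy-N,3,3-trimethyl-2-(naphthalen-2-ylmethoxy)octa-4,6-dienamide | CON(C)C(=O)[C@@H](OCc1ccc2ccccc2c1)C(C)(C)/C=C/C=C/C | intermediate
9 | (2S,4E,6E)-3,3-dimethyl-2-(naphthalen-2-ylmethoxy)octa-4,6-dienal | O=C[C@@H](OCc1ccc2ccccc2c1)C(C)(C)/C=C/C=C/C | intermediate
10 | methyl 3-methylbut-2-enoate | COC(=O)C=C(C)C | starting material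
11 | lithium 1-methoxy-3-methylbuta-1,3-dien-1-olate | [Li]OC(OC)=CC(C)=C | intermediate
12 | 1-methoxy-3-methyl-1-(trimethylsilyloxy)buta-1,3-diene (mixture about C1=C2) | COC(O[Si](C)(C)C)=CC(C)=C | intermediate
13 | methyl (2E,5S,6S,8E,10E)-5-hydroxy-3,7,7-trimethyl-6-(naphthalen-2-ylmethoxy)dodeca-2,8,10-trienoate | COC(=O)/C=C(\C)C[C@H](O)[C@@H](OCc1ccc2ccccc2c1)C(C)(C)/C=C/C=C/C | intermediate
14 | methyl (2E,5S,6S,8E,10E)-5-(tert-butyldimethylsilyloxy)-3,7,7-trimethyl-6-(naphthalen-2-ylmethoxy)dodeca-2,8,10-trienoate | COC(=O)/C=C(\C)C[C@H](O[Si](C)(C)C(C)(C)C)[C@@H](OCc1ccc2ccccc2c1)C(C)(C)/C=C/C=C/C | intermediate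
15 | methyl (1R,2R,4aS,6S,7S,8aR)-7-(tert-butyldimethylsilyloxy)-2,5,5,8a-tetramethyl-6-(naphthalen-2-ylmethoxy)-1,2,4a,5,6,7,8,8a-octahydronaphthalene-1-carboxylate | COC(=O)[C@@H]1[C@H](C)C=C[C@@H]2C(C)(C)[C@H](OCc3ccc4ccccc4c3)[C@@H](O[Si](C)(C)C(C)(C)C)C[C@@]12C | intermediate
16 | C7 alkylborane of 15 (boron on the face of the C5 hydrogen) | COC(=O)[C@@H]1[C@H](C)[C@@H](B)C[C@@H]2C(C)(C)[C@H](OCc3ccc4ccccc4c3)[C@@H](O[Si](C)(C)C(C)(C)C)C[C@@]12C | intermediate
17 | methyl (1R,2S,3S,4aS,6S,7S,8aR)-7-(tert-butyldimethylsilyloxy)-3-hydroxy-2,5,5,8a-tetramethyl-6-(naphthalen-2-ylmethoxy)decahydronaphthalene-1-carboxylate | COC(=O)[C@@H]1[C@H](C)[C@@H](O)C[C@@H]2C(C)(C)[C@H](OCc3ccc4ccccc4c3)[C@@H](O[Si](C)(C)C(C)(C)C)C[C@@]12C | intermediate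
18 | methyl (1R,2S,4aS,6S,7S,8aR)-7-(tert-butyldimethylsilyloxy)-2,5,5,8a-tetramethyl-6-(naphthalen-2-ylmethoxy)-3-oxodecahydronaphthalene-1-carboxylate | COC(=O)[C@@H]1[C@H](C)C(=O)C[C@@H]2C(C)(C)[C@H](OCc3ccc4ccccc4c3)[C@@H](O[Si](C)(C)C(C)(C)C)C[C@@]12C | intermediate
19 | bromomagnesium C7–C8 enolate of 18 | COC(=O)[C@@H]1C(C)=C(O[Mg]Br)C[C@@H]2C(C)(C)[C@H](OCc3ccc4ccccc4c3)[C@@H](O[Si](C)(C)C(C)(C)C)C[C@@]12C | intermediate
20 | methyl (1S,4aS,6S,7S,8aR)-7-(tert-butyldimethylsilyloxy)-2,5,5,8a-tetramethyl-6-(naphthalen-2-ylmethoxy)-3-(trifluoromethylsulfonyloxy)-1,4,4a,5,6,7,8,8a-octahydronaphthalene-1-carboxylate | COC(=O)[C@@H]1C(C)=C(OS(=O)(=O)C(F)(F)F)C[C@@H]2C(C)(C)[C@H](OCc3ccc4ccccc4c3)[C@@H](O[Si](C)(C)C(C)(C)C)C[C@@]12C | intermediate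
21 | methyl (1R,4aS,6S,7S,8aR)-7-(tert-butyldimethylsilyloxy)-2,5,5,8a-tetramethyl-6-(naphthalen-2-ylmethoxy)-1,4,4a,5,6,7,8,8a-octahydronaphthalene-1-carboxylate | COC(=O)[C@@H]1C(C)=CC[C@@H]2C(C)(C)[C@H](OCc3ccc4ccccc4c3)[C@@H](O[Si](C)(C)C(C)(C)C)C[C@@]12C | intermediate
22 | [(1R,4aS,6S,7S,8aR)-7-(tert-butyldimethylsilyloxy)-2,5,5,8a-tetramethyl-6-(naphthalen-2-ylmethoxy)-1,4,4a,5,6,7,8,8a-octahydronaphthalen-1-yl]methanol | OC[C@@H]1C(C)=CC[C@@H]2C(C)(C)[C@H](OCc3ccc4ccccc4c3)[C@@H](O[Si](C)(C)C(C)(C)C)C[C@@]12C | intermediate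
23 | (1R,4aS,6S,7S,8aR)-7-(tert-butyldimethylsilyloxy)-1-(iodomethyl)-2,5,5,8a-tetramethyl-6-(naphthalen-2-ylmethoxy)-1,4,4a,5,6,7,8,8a-octahydronaphthalene | IC[C@@H]1C(C)=CC[C@@H]2C(C)(C)[C@H](OCc3ccc4ccccc4c3)[C@@H](O[Si](C)(C)C(C)(C)C)C[C@@]12C | intermediate
24 | (E)-4-chloro-3-methylbut-2-enyl acetate | CC(=O)OC/C=C(\C)CCl | starting material
25 | iodomagnesium reagent from 23 (Mg on C11) | I[Mg]C[C@@H]1C(C)=CC[C@@H]2C(C)(C)[C@H](OCc3ccc4ccccc4c3)[C@@H](O[Si](C)(C)C(C)(C)C)C[C@@]12C | intermediate
26 | (2E)-5-[(1R,4aS,6S,7S,8aS)-7-(tert-butyldimethylsilyloxy)-2,5,5,8a-tetramethyl-6-(naphthalen-2-ylmethoxy)-1,4,4a,5,6,7,8,8a-octahydronaphthalen-1-yl]-3-methylpent-2-en-1-yl acetate | CC(=O)OC/C=C(\C)CC[C@@H]1C(C)=CC[C@@H]2C(C)(C)[C@H](OCc3ccc4ccccc4c3)[C@@H](O[Si](C)(C)C(C)(C)C)C[C@@]12C | intermediate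
27 | (2E)-5-[(1R,4aS,6S,7S,8aS)-7-hydroxy-2,5,5,8a-tetramethyl-6-(naphthalen-2-ylmethoxy)-1,4,4a,5,6,7,8,8a-octahydronaphthalen-1-yl]-3-methylpent-2-en-1-yl acetate | CC(=O)OC/C=C(\C)CC[C@@H]1C(C)=CC[C@@H]2C(C)(C)[C@H](OCc3ccc4ccccc4c3)[C@@H](O)C[C@@]12C | intermediate
28 | (2E)-3-methyl-5-[(1R,4aS,6S,8aS)-2,5,5,8a-tetramethyl-6-(naphthalen-2-ylmethoxy)-7-oxo-1,4,4a,5,6,7,8,8a-octahydronaphthalen-1-yl]pent-2-en-1-yl acetate | CC(=O)OC/C=C(\C)CC[C@@H]1C(C)=CC[C@@H]2C(C)(C)[C@H](OCc3ccc4ccccc4c3)C(=O)C[C@@]12C | intermediate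
29 | (2E)-5-[(1R,4aS,6S,8aS)-6-hydroxy-2,5,5,8a-tetramethyl-7-oxo-1,4,4a,5,6,7,8,8a-octahydronaphthalen-1-yl]-3-methylpent-2-en-1-yl acetate | CC(=O)OC/C=C(\C)CC[C@@H]1C(C)=CC[C@@H]2C(C)(C)[C@H](O)C(=O)C[C@@]12C | target

## Step count and least certain steps

Total: 20 steps. Longest linear sequence: 18 steps (1 → 29 through steps 1–3, 5, 6 and 8–20); steps 4 and 7 prepare reagents 6 and 12.

**Step 10 (key step).** The trisubstituted dienophile may react too slowly. The warming then needed could bring ionisation of the naphthylmethyl ether by the Lewis acid, cationic loss of the diene, or leakage through the exo transition state to the cis-fused isomer. The fallback keeps the same bonds but uses a stronger dienophile. It sets out from 14: reduction with i-Bu2AlH gives the trienol F1, oxidation with MnO2 gives the trienal F2, and the enal is cyclised with Me2AlCl at −78 °C (or thermally) to the cycloadduct aldehyde F3. Oxidation with NaClO2 to the acid F4 and esterification with Me3SiCHN2 come back to the route at 15.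

**Step 8.** Chelation may be incomplete, so that open-chain attack gives the 2,3-anti isomer, and part of the enoate may form with Z geometry and be lost by lactonisation. The fallback builds the enoate by carbometalation and sets out from 9. Allenyltributylstannane (Bu3SnCH=C=CH2) with MgBr2·OEt2 adds under the same chelation control to give the homopropargylic alcohol F5, and TBSOTf gives its silyl ether F6. Negishi carboalumination (AlMe3, Cp2ZrCl2) adds methyl and aluminium syn across the alkyne to the alkenylalane F7, which ClCO2Me converts into the (E)-enoate; the route is rejoined at 14.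

**Step 11.** Boron may be delivered to C6 in competition with C7, and excess borane may slowly reduce the ester. The fallback avoids oxygenation altogether. It sets out from 15 and moves the alkene directly by metal-hydride isomerisation with RuHCl(CO)(PPh3)3 in toluene at 80 °C; relief of the 1,3-diaxial C8/C10 methyl interaction drives the shift to C7=C8. It comes back to the route at 21 and makes no new compound.

**Step 13.** Enolisation toward C6, or incomplete equilibration, would give the C6–C7 triflate and, after reduction, return 15. The fallback replaces triflate reduction by dehydration and sets out from 18. NaOMe in MeOH equilibrates C8 to the ketone with the equatorial methyl F8, and LiBH(s-Bu)3 delivers hydride equatorially to give the axial alcohol F9. POCl3 in pyridine then eliminates anti toward the tertiary C8 hydrogen; the route is rejoined at 21.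

**Step 17.** Magnesium insertion into the hindered iodide may be accompanied by homocoupling or reduction, and the Grignard reagent may attack the acetate carbonyl or substitute at C14. The fallback couples through a sulfone-stabilised carbanion and sets out from 23 and 24. PhSO2Na displaces the chloride of 24 to give the sulfone acetate F10, and K2CO3 in MeOH gives the hydroxy sulfone F11. Double deprotonation with n-BuLi gives the dilithio derivative F12, which is alkylated on carbon by 23 to the coupled hydroxy sulfone F13. Reductive desulfonylation with LiBHEt3 and catalytic PdCl2(dppp) gives the allylic alcohol F14, and acetylation with Ac2O in pyridine comes back to the route at 26.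

## Further compounds

F1 | step 10 | (2E,5S,6S,8E,10E)-5-(tert-butyldimethylsilyloxy)-3,7,7-trimethyl-6-(naphthalen-2-ylmethoxy)dodeca-2,8,10-trien-1-ol | OC/C=C(\C)C[C@H](O[Si](C)(C)C(C)(C)C)[C@@H](OCc1ccc2ccccc2c1)C(C)(C)/C=C/C=C/C
F2 | step 10 | (2E,5S,6S,8E,10E)-5-(tert-butyldimethylsilyloxy)-3,7,7-trimethyl-6-(naphthalen-2-ylmethoxy)dodeca-2,8,10-trienal | O=C/C=C(\C)C[C@H](O[Si](C)(C)C(C)(C)C)[C@@H](OCc1ccc2ccccc2c1)C(C)(C)/C=C/C=C/C
F3 | step 10 | (1R,2R,4aS,6S,7S,8aR)-7-(tert-butyldimethylsilyloxy)-2,5,5,8a-tetramethyl-6-(naphthalen-2-ylmethoxy)-1,2,4a,5,6,7,8,8a-octahydronaphthalene-1-carbaldehyde | O=C[C@@H]1[C@H](C)C=C[C@@H]2C(C)(C)[C@H](OCc3ccc4ccccc4c3)[C@@H](O[Si](C)(C)C(C)(C)C)C[C@@]12C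
F4 | step 10 | (1R,2R,4aS,6S,7S,8aR)-7-(tert-butyldimethylsilyloxy)-2,5,5,8a-tetramethyl-6-(naphthalen-2-ylmethoxy)-1,2,4a,5,6,7,8,8a-octahydronaphthalene-1-carboxylic acid | OC(=O)[C@@H]1[C@H](C)C=C[C@@H]2C(C)(C)[C@H](OCc3ccc4ccccc4c3)[C@@H](O[Si](C)(C)C(C)(C)C)C[C@@]12C
F5 | step 8 | (4S,5S,7E,9E)-6,6-dimethyl-5-(naphthalen-2-ylmethoxy)undeca-7,9-dien-1-yn-4-ol | C#CC[C@H](O)[C@@H](OCc1ccc2ccccc2c1)C(C)(C)/C=C/C=C/C
F6 | step 8 | tert-butyl{[(4S,5S,7E,9E)-6,6-dimethyl-5-(naphthalen-2-ylmethoxy)undeca-7,9-dien-1-yn-4-yl]oxy}dimethylsilane | C#CC[C@H](O[Si](C)(C)C(C)(C)C)[C@@H](OCc1ccc2ccccc2c1)C(C)(C)/C=C/C=C/C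
F7 | step 8 | (E)-alkenyldimethylalane from F6 (Al on C9, methyl on C10) | C[Al](C)/C=C(\C)C[C@H](O[Si](C)(C)C(C)(C)C)[C@@H](OCc1ccc2ccccc2c1)C(C)(C)/C=C/C=C/C
F0 | step 11 | none | none
F8 | step 13 | methyl (1R,2R,4aS,6S,7S,8aR)-7-(tert-butyldimethylsilyloxy)-2,5,5,8a-tetramethyl-6-(naphthalen-2-ylmethoxy)-3-oxodecahydronaphthalene-1-carboxylate (C8 epimer of 18) | COC(=O)[C@@H]1[C@@H](C)C(=O)C[C@@H]2C(C)(C)[C@H](OCc3ccc4ccccc4c3)[C@@H](O[Si](C)(C)C(C)(C)C)C[C@@]12C
F9 | step 13 | methyl (1R,2R,3S,4aS,6S,7S,8aR)-7-(tert-butyldimethylsilyloxy)-3-hydroxy-2,5,5,8a-tetramethyl-6-(naphthalen-2-ylmethoxy)decahydronaphthalene-1-carboxylate (axial C7 alcohol) | COC(=O)[C@@H]1[C@@H](C)[C@@H](O)C[C@@H]2C(C)(C)[C@H](OCc3ccc4ccccc4c3)[C@@H](O[Si](C)(C)C(C)(C)C)C[C@@]12C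
F10 | step 17 | (2E)-3-methyl-4-(phenylsulfonyl)but-2-en-1-yl acetate | CC(=O)OC/C=C(\C)CS(=O)(=O)c1ccccc1
F11 | step 17 | (2E)-3-methyl-4-(phenylsulfonyl)but-2-en-1-ol | OC/C=C(\C)CS(=O)(=O)c1ccccc1
F12 | step 17 | O,C-dilithio derivative of F11 | [Li]OC/C=C(\C)C([Li])S(=O)(=O)c1ccccc1
F13 | step 17 | (2E)-5-[(1R,4aS,6S,7S,8aS)-7-(tert-butyldimethylsilyloxy)-2,5,5,8a-tetramethyl-6-(naphthalen-2-ylmethoxy)-1,4,4a,5,6,7,8,8a-octahydronaphthalen-1-yl]-3-methyl-4-(phenylsulfonyl)pent-2-en-1-ol (both C12 epimers) | OC/C=C(\C)C(C[C@@H]1C(C)=CC[C@@H]2C(C)(C)[C@H](OCc3ccc4ccccc4c3)[C@@H](O[Si](C)(C)C(C)(C)C)C[C@@]12C)S(=O)(=O)c1ccccc1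
F14 | step 17 | (2E)-5-[(1R,4aS,6S,7S,8aS)-7-(tert-butyldimethylsilyloxy)-2,5,5,8a-tetramethyl-6-(naphthalen-2-ylmethoxy)-1,4,4a,5,6,7,8,8a-octahydronaphthalen-1-yl]-3-methylpent-2-en-1-ol | OC/C=C(\C)CC[C@@H]1C(C)=CC[C@@H]2C(C)(C)[C@H](OCc3ccc4ccccc4c3)[C@@H](O[Si](C)(C)C(C)(C)C)C[C@@]12C
A1 | alternative 1 | 6-(tert-butyldimethylsilyloxy)-4a,8,8-trimethyl-4-[2-(2-methyl-1,3-dioxolan-2-yl)ethyl]-4,4a,5,6,7,8-hexahydronaphthalen-2(3H)-one | CC1(OCCO1)CC[C@@H]2CC(=O)C=C3C(C)(C)C[C@@H](O[Si](C)(C)C(C)(C)C)C[C@@]23C
A2 | alternative 2 | cis-fused 7-(tert-butyldimethylsilyloxy)-2,5,5,8a-tetramethyl-4a,5,8,8a-tetrahydronaphthalene-1,4-dione | O=C1C(C)=CC(=O)[C@H]2C(C)(C)C=C(O[Si](C)(C)C(C)(C)C)C[C@@]12C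
A3 | alternative 2 | 2,6-dimethyl-1,4-benzoquinone | CC1=CC(=O)C=C(C)C1=O
A4 | alternative 2 | tert-butyldimethyl[(4-methylpenta-1,3-dien-2-yl)oxy]silane | C=C(O[Si](C)(C)C(C)(C)C)C=C(C)C
A5 | alternative 3 | ethyl 7-(tert-butyldimethylsilyloxy)-2,5,5,8a-tetramethyl-1,5,6,7,8,8a-hexahydronaphthalene-1-carboxylate | CCOC(=O)[C@@H]1C(C)=CC=C2C(C)(C)C[C@@H](O[Si](C)(C)C(C)(C)C)C[C@@]12C
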